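**Plan**

1. Retrosynthesis first closes the hydroxy acid to its dihydrocoumarin, a temporary lactone ring between the C5 phenol and the carboxyl group. This is traced back to the 4-propylcoumarin, so the side-chain stereocentre becomes a C=C bond.
2. The dihydropyran ring is then cut at O1–C8a and C4–C4a at once. This leaves a 7-iodocoumarin with a free neighbouring C–H and trans-2,3-dimethyloxetane.
3. Enabling feature: O1 and C4 sit on the adjacent arene carbons C8a and C4a. The other neighbour of C8a (C8) carries the prenyl group, and O1–C2–C3–C4 are exactly the four ring atoms of an oxetane. An aryl iodide with one blocked and one free ortho position is a Catellani substrate, and ring strain makes the oxetane both alkylating agent and alkoxide source.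
4. Forward: Pechmann condensation builds the benzene and lactone rings, Claisen rearrangement and cross metathesis place the prenyl group, the annulation adds the dihydropyran ring, and conjugate reduction and saponification finish.
5. Stereochemistry: C2 comes from ethyl (S)-3-hydroxybutanoate and C3 from a Fráter–Seebach methylation (anti, hence trans in the ring). Both pass through the oxetane with retention. The side-chain centre comes from a ligand-controlled CuH conjugate reduction.

Key step: step 10

Assumption: (S)-DTBM-SEGPHOS is taken as the ligand antipode that sends hydride to the C4 Si face of 14; if a test run shows the opposite sense, the equally available (R)-ligand takes its place.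

**Route**

Step 1
Reactants: 1 5-iodoresorcinol; 2 ethyl 3-oxohexanoate
Product: 3 5-hydroxy-7-iodo-4-propyl-2H-chromen-2-one
Conditions: MeSO3H (neat), rt to 40 °C
Reagents that add atoms: none
Why: Pechmann condensation (transesterification, intramolecular hydroxyalkylation, dehydration) should close at the resorcinol carbon between the two hydroxyls, as with other 5-substituted resorcinols, because closure at the alternative position would press iodine against the propyl group in the peri position, and iodine, being meta to both hydroxyls, is not exposed to protodeiodination.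

Step 2
Reactants: 3 5-hydroxy-7-iodo-4-propyl-2H-chromen-2-one
Product: 4 7-iodo-5-(prop-2-en-1-yloxy)-4-propyl-2H-chromen-2-one
Conditions: allyl bromide, K2CO3, acetone, reflux
Reagents that add atoms: allyl bromide, C=CCBr
Why: Williamson ether synthesis on the only acidic OH of 3, the coumarin lactone being stable to carbonate in an aprotic solvent.

Step 3
Reactants: 4 7-iodo-5-(prop-2-en-1-yloxy)-4-propyl-2H-chromen-2-one
Product: 5 5-hydroxy-7-iodo-6-(prop-2-en-1-yl)-4-propyl-2H-chromen-2-one
Conditions: 1,2-dichlorobenzene, 180 °C, sealed tube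
Reagents that add atoms: none
Why: Aromatic Claisen rearrangement, a [3,3] shift followed by tautomerisation, can deliver the allyl group only to C6 because the other ortho position of the C5 oxygen is the ring-fusion carbon C4a, which places the carbon substituent between oxygen and iodine without any regiochemical choice.

Step 4
Reactants: 5 5-hydroxy-7-iodo-6-(prop-2-en-1-yl)-4-propyl-2H-chromen-2-one
Product: 6 7-iodo-5-methoxy-6-(prop-2-en-1-yl)-4-propyl-2H-chromen-2-one
Conditions: MeI, K2CO3, DMF, rt to 40 °C
Reagents that add atoms: iodomethane, CI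
Why: Williamson O-methylation of the liberated phenol fixes the methyl ether of the target and differentiates it from the lactone oxygen that will become the free phenol.

Step 5
Reactants: 6 7-iodo-5-methoxy-6-(prop-2-en-1-yl)-4-propyl-2H-chromen-2-one
Product: 7 7-iodo-5-methoxy-6-(3-methylbut-2-en-1-yl)-4-propyl-2H-chromen-2-one
Conditions: second-generation Grubbs catalyst (5 mol %), 2-methyl-2-butene/CH2Cl2 1:1, 40 °C, sealed tube
Reagents that add atoms: 2-methyl-2-butene, CC=C(C)C
Why: Olefin cross metathesis of the terminal allyl group with an excess of 2-methyl-2-butene is the standard allyl-to-prenyl conversion, and neither the aryl iodide nor the electron-poor trisubstituted coumarin C3=C4 bond takes part.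

Step 6
Reactants: 8 ethyl (3S)-3-hydroxybutanoate
Product: 10 ethyl (2S,3S)-3-hydroxy-2-methylbutanoate, via dilithium alkoxide-enolate 9 (not isolated)
Conditions: LDA (2.2 equiv, commercial solution), THF, −78 to −20 °C; MeI, DMPU, −78 to 0 °C; 1 M HCl
Reagents that add atoms: lithium diisopropylamide, [Li]N(C(C)C)C(C)C (its lithium is held by 9 only); iodomethane, CI
Why: Fráter–Seebach alkylation, in which the lithium-chelated six-membered alkoxide-enolate 9 is methylated on the face opposite to the C3 methyl group, which sets C2 anti to the hydroxyl-bearing centre, (2S,3S).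

Step 7
Reactants: 10 ethyl (2S,3S)-3-hydroxy-2-methylbutanoate
Product: 11 (2R,3S)-2-methylbutane-1,3-diol
Conditions: LiAlH4, THF, 0 °C to rt; Na2SO4·10H2O quench
Reagents that add atoms: none
Why: Standard LiAlH4 reduction of an ester to the primary alcohol, which touches neither stereocentre.

Step 8
Reactants: 11 (2R,3S)-2-methylbutane-1,3-diol
Product: 12 (2R,3S)-3-hydroxy-2-methylbutyl 4-methylbenzenesulfonate
Conditions: TsCl (1.05 equiv), pyridine, CH2Cl2, 0 °C
Reagents that add atoms: 4-methylbenzenesulfonyl chloride, Cc1ccc(cc1)S(=O)(=O)Cl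
Why: Selective sulfonylation of the less hindered primary hydroxyl of a primary/secondary 1,3-diol with one equivalent of TsCl at low temperature.

Step 9
Reactants: 12 (2R,3S)-3-hydroxy-2-methylbutyl 4-methylbenzenesulfonate
Product: 13 (2S,3R)-2,3-dimethyloxetane
Conditions: NaH (1.2 equiv), triglyme, 0 to 60 °C, product distilled from the flask into a cold trap
Reagents that add atoms: none
Why: Intramolecular Williamson etherification (4-exo-tet) of the secondary alkoxide onto the primary tosylate breaks no bond at either stereocentre, so the anti diol relationship becomes the trans-2,3-dimethyloxetane.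

Step 10
Reactants: 7 7-iodo-5-methoxy-6-(3-methylbut-2-en-1-yl)-4-propyl-2H-chromen-2-one; 13 (2S,3R)-2,3-dimethyloxetane
Product: 14 (8S,9R)-5-methoxy-8,9-dimethyl-6-(3-methylbut-2-en-1-yl)-4-propyl-9,10-dihydro-2H,8H-pyrano[2,3-f]chromen-2-one
Conditions: Pd(OAc)2 (10 mol %), RuPhos (20 mol %), isopropyl 5-norbornene-2-carboxylate (50 mol %), 13 (3 equiv), LiI (30 mol %), Cs2CO3 (2.5 equiv), 1,4-dioxane, 110 °C, sealed tube
Reagents that add atoms: none
Why: Proposed new method: zerovalent palladium inserts into the C7–I bond of 7, norbornene carbopalladation and carbonate-assisted palladation of the only free ortho C8–H give the aryl-norbornyl palladacycle of divalent palladium, whose electron-rich metal opens the Li+-activated oxetane by SN2 attack at its unsubstituted CH2 (about 25 kcal/mol of ring strain pays for the alkoxide leaving group, and LiI may also pre-open the ring to the γ-iodoalkoxide, a classical alkyl halide electrophile), and aryl–CH2 reductive elimination from tetravalent palladium forms C10–C10a. With both ortho positions now filled (prenyl at C6, new chain at C8 of the coumarin) norbornene is expelled by β-carbon elimination and the tethered alkoxide binds to the aryl-palladium centre. The closest known reaction types are the Catellani-type annulation of aryl iodides with epoxides to 2,3-dihydrobenzofurans and the palladium-catalysed intramolecular etherification of secondary alcohols to chromans, whereas an oxetane as the alkylating partner is the untested element. The dihydropyran ring is closed by C(sp2)–O reductive elimination from a seven-membered aryl-palladium alkoxide, a formal (4+2) annulation of the O–C–C–C unit onto C7 and C8 of the coumarin. No new stereocentre is made, since C8 and C9 of 14 come from 13 with retention because only the CH2–O bond of the oxetane is broken. The step needs site selectivity on the arene (the prenyl group blocks C6 and supplies the ortho substituent that drives norbornene extrusion), opening of the oxetane at the primary and not the secondary carbon (SN2 sterics), and C–O reductive elimination faster than β-hydride elimination (bulky RuPhos and two ortho substituents), while the trisubstituted prenyl and coumarin C3=C4 alkenes are poor insertion partners next to strained norbornene.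

Step 11
Reactants: 14 (8S,9R)-5-methoxy-8,9-dimethyl-6-(3-methylbut-2-en-1-yl)-4-propyl-9,10-dihydro-2H,8H-pyrano[2,3-f]chromen-2-one
Product: 16 (4R,8S,9R)-5-methoxy-8,9-dimethyl-6-(3-methylbut-2-en-1-yl)-4-propyl-3,4,9,10-tetrahydro-2H,8H-pyrano[2,3-f]chromen-2-one, via silyl ketene acetal 15 (not isolated)
Conditions: Cu(OAc)2·H2O (5 mol %), (S)-DTBM-SEGPHOS (5.5 mol %), (EtO)2MeSiH (1.5 equiv), toluene, 0 °C to rt, no alcohol additive; then H2O/AcOH
Reagents that add atoms: diethoxy(methyl)silane, C[SiH](OCC)OCC (its silyl group is held by 15 only)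
Why: Ligand-controlled asymmetric CuH conjugate reduction of a β,β-disubstituted unsaturated lactone, in which the chiral copper hydride adds hydride to the C4 Si face to set 4R, the copper enolate is trapped by the silane as silyl ketene acetal 15 that shields the reactive aryl lactone from further reduction until the aqueous work-up, and the unactivated prenyl alkene is not hydrocuprated.

Step 12
Reactants: 16 (4R,8S,9R)-5-methoxy-8,9-dimethyl-6-(3-methylbut-2-en-1-yl)-4-propyl-3,4,9,10-tetrahydro-2H,8H-pyrano[2,3-f]chromen-2-one
Product: 17 (3R)-3-[(2S,3R)-5-hydroxy-7-methoxy-2,3-dimethyl-8-(3-methylbut-2-en-1-yl)-3,4-dihydro-2H-chromen-6-yl]hexanoic acid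
Conditions: LiOH (4 equiv), THF/H2O 3:1, 0 °C to rt; cold 0.5 M HCl to pH 4, EtOAc extraction, no heating
Reagents that add atoms: lithium hydroxide, [Li+].[OH-]
Why: Saponification of the activated aryl ester opens the temporary lactone ring and releases at once the C5 phenol and the carboxylic acid, no stereocentre being α to the carbonyl group, and a cold, weakly acidic work-up avoids relactonisation.

**Compound list**

1 | 5-iodoresorcinol (5-iodobenzene-1,3-diol) | Oc1cc(O)cc(I)c1 | starting material
2 | ethyl 3-oxohexanoate | CCCC(=O)CC(=O)OCC | starting material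
3 | 5-hydroxy-7-iodo-4-propyl-2H-chromen-2-one | CCCC1=CC(=O)Oc2cc(I)cc(O)c12 | intermediate
4 | 7-iodo-5-(prop-2-en-1-yloxy)-4-propyl-2H-chromen-2-one | CCCC1=CC(=O)Oc2cc(I)cc(OCC=C)c12 | intermediate
5 | 5-hydroxy-7-iodo-6-(prop-2-en-1-yl)-4-propyl-2H-chromen-2-one | CCCC1=CC(=O)Oc2cc(I)c(CC=C)c(O)c12 | intermediate
6 | 7-iodo-5-methoxy-6-(prop-2-en-1-yl)-4-propyl-2H-chromen-2-one | CCCC1=CC(=O)Oc2cc(I)c(CC=C)c(OC)c12 | intermediate
7 | 7-iodo-5-methoxy-6-(3-methylbut-2-en-1-yl)-4-propyl-2H-chromen-2-one | CCCC1=CC(=O)Oc2cc(I)c(CC=C(C)C)c(OC)c12 | intermediate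
8 | ethyl (3S)-3-hydroxybutanoate | O[C@@H](C)CC(=O)OCC | starting material
9 | dilithium alkoxide-enolate of 8 (lithium-chelated, enolate oxygen cis to C3) | [Li]O[C@@H](C)/C=C(\O[Li])OCC | intermediate
10 | ethyl (2S,3S)-3-hydroxy-2-methylbutanoate | O[C@@H](C)[C@H](C)C(=O)OCC | intermediate
11 | (2R,3S)-2-methylbutane-1,3-diol | O[C@@H](C)[C@H](C)CO | intermediate
12 | (2R,3S)-3-hydroxy-2-methylbutyl 4-methylbenzenesulfonate | O[C@@H](C)[C@H](C)COS(=O)(=O)c1ccc(C)cc1 | intermediate
13 | (2S,3R)-2,3-dimethyloxetane (trans) | O1[C@@H](C)[C@H](C)C1 | intermediate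
14 | (8S,9R)-5-methoxy-8,9-dimethyl-6-(3-methylbut-2-en-1-yl)-4-propyl-9,10-dihydro-2H,8H-pyrano[2,3-f]chromen-2-one | CCCC1=CC(=O)Oc2c1c(OC)c(CC=C(C)C)c3O[C@@H](C)[C@H](C)Cc23 | intermediate
15 | (4R,8S,9R)-2-[diethoxy(methyl)silyl]oxy-4H-chromene form of 16 (silyl ketene acetal) | CCC[C@@H]1C=C(O[Si](C)(OCC)OCC)Oc2c1c(OC)c(CC=C(C)C)c3O[C@@H](C)[C@H](C)Cc23 | intermediate
16 | (4R,8S,9R)-5-methoxy-8,9-dimethyl-6-(3-methylbut-2-en-1-yl)-4-propyl-3,4,9,10-tetrahydro-2H,8H-pyrano[2,3-f]chromen-2-one | CCC[C@@H]1CC(=O)Oc2c1c(OC)c(CC=C(C)C)c3O[C@@H](C)[C@H](C)Cc23 | intermediate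
17 | (3R)-3-[(2S,3R)-5-hydroxy-7-methoxy-2,3-dimethyl-8-(3-methylbut-2-en-1-yl)-3,4-dihydro-2H-chromen-6-yl]hexanoic acid | CCC[C@H](CC(=O)O)c1c(O)c2c(c(CC=C(C)C)c1OC)O[C@@H](C)[C@H](C)C2 | target

**Step count**

Total step count: 12. Longest linear sequence: 8 (steps 1–5 and 10–12). The oxetane branch (steps 6–9) joins at step 10.

**Steps most likely to fail**

Step 10 (Proposed new method).
- What may go wrong: the palladacycle may open the oxetane too slowly, so that norbornene-derived side reactions or simple reduction of the aryl iodide take over. The palladium alkoxide may also undergo β-hydride elimination before C–O bond formation.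
- Fallback: it sets out from 11 and 7, comes back at 14, and makes the two bonds one after the other with known reactions.
- Diol 11 is silylated at the primary hydroxyl (TBSCl, imidazole, CH2Cl2) to (2S,3R)-4-[(tert-butyldimethylsilyl)oxy]-3-methylbutan-2-ol F1.
- Ullmann-type C–O coupling of 7 with F1 (CuI, 3,4,7,8-tetramethyl-1,10-phenanthroline, Cs2CO3, toluene, 110 °C) should give the aryl sec-alkyl ether 7-{[(2S,3R)-4-(tert-butyldimethylsilyloxy)-3-methylbutan-2-yl]oxy}-5-methoxy-6-(3-methylbut-2-en-1-yl)-4-propyl-2H-chromen-2-one F2, with retention at the carbinol carbon.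
- TBAF in THF frees the primary alcohol 7-{[(2S,3R)-4-hydroxy-3-methylbutan-2-yl]oxy}-5-methoxy-6-(3-methylbut-2-en-1-yl)-4-propyl-2H-chromen-2-one F3.
- An Appel reaction (I2, PPh3, imidazole) turns F3 into the primary iodide 7-{[(2S,3S)-4-iodo-3-methylbutan-2-yl]oxy}-5-methoxy-6-(3-methylbut-2-en-1-yl)-4-propyl-2H-chromen-2-one F4.
- A palladium-catalysed ring-forming aromatic C–H alkylation with the unactivated alkyl iodide (Pd(PPh3)4, K3PO4, 1,4-dioxane, 100 °C) closes the six-membered ring at the only free ortho position to give 14.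

Step 11.
- What may go wrong: facial selectivity may be poor, or turnover slow, at the crowded and electron-rich C4 flanked by the peri methoxy group. The lactone may also be partly reduced further.
- Fallback: it sets out from 14, comes back at 16, and replaces catalytic induction by a resolution.
- Achiral conjugate reduction (Cu(OAc)2·H2O, 1,2-bis(diphenylphosphino)benzene, polymethylhydrosiloxane, toluene) gives the C4-epimeric mixture of the dihydrocoumarin F5.
- Aminolysis of the activated aryl lactone with (S)-1-phenylethylamine (toluene, 60 °C) gives two diastereomeric hydroxy amides, to be separated by chromatography or crystallisation. They are (3R)-3-[(2S,3R)-5-hydroxy-7-methoxy-2,3-dimethyl-8-(3-methylbut-2-en-1-yl)chroman-6-yl]-N-[(1S)-1-phenylethyl]hexanamide F6 and its (3S) epimer F7.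
- Warming F6 in AcOH/toluene lets the neighbouring phenol expel the amine and re-form 16.

Step 1.
- What may go wrong: ring closure may occur at the wrong resorcinol carbon, or condensation of the iodine-deactivated ring may be sluggish.
- Fallback: it sets out from 2, comes back at 3, and removes the regiochemical question by symmetry.
- Pechmann condensation of 2 with commercial phloroglucinol (MeSO3H, rt) gives 5,7-dihydroxy-4-propyl-2H-chromen-2-one F8.
- The more acidic and unhindered C7 hydroxyl is triflated selectively (PhNTf2, K2CO3, DMF, 0 °C) to 5-hydroxy-2-oxo-4-propyl-2H-chromen-7-yl trifluoromethanesulfonate F9.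
- Ruthenium-catalysed triflate-to-iodide exchange ([Cp*Ru(MeCN)3]OTf, NaI, 1,3-dimethyl-2-imidazolidinone, 100 °C) gives 3.

**Further compounds**

F1 | step 10 | (2S,3R)-4-[(tert-butyldimethylsilyl)oxy]-3-methylbutan-2-ol | O[C@@H](C)[C@H](C)CO[Si](C)(C)C(C)(C)C
F2 | step 10 | 7-{[(2S,3R)-4-(tert-butyldimethylsilyloxy)-3-methylbutan-2-yl]oxy}-5-methoxy-6-(3-methylbut-2-en-1-yl)-4-propyl-2H-chromen-2-one | CCCC1=CC(=O)Oc2cc(O[C@@H](C)[C@H](C)CO[Si](C)(C)C(C)(C)C)c(CC=C(C)C)c(OC)c12
F3 | step 10 | 7-{[(2S,3R)-4-hydroxy-3-methylbutan-2-yl]oxy}-5-methoxy-6-(3-methylbut-2-en-1-yl)-4-propyl-2H-chromen-2-one | CCCC1=CC(=O)Oc2cc(O[C@@H](C)[C@H](C)CO)c(CC=C(C)C)c(OC)c12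
F4 | step 10 | 7-{[(2S,3S)-4-iodo-3-methylbutan-2-yl]oxy}-5-methoxy-6-(3-methylbut-2-en-1-yl)-4-propyl-2H-chromen-2-one | CCCC1=CC(=O)Oc2cc(O[C@@H](C)[C@H](C)CI)c(CC=C(C)C)c(OC)c12
F5 | step 11 | (8S,9R)-5-methoxy-8,9-dimethyl-6-(3-methylbut-2-en-1-yl)-4-propyl-3,4,9,10-tetrahydro-2H,8H-pyrano[2,3-f]chromen-2-one, mixture of C4 epimers | CCCC1CC(=O)Oc2c1c(OC)c(CC=C(C)C)c3O[C@@H](C)[C@H](C)Cc23
F6 | step 11 | (3R)-3-[(2S,3R)-5-hydroxy-7-methoxy-2,3-dimethyl-8-(3-methylbut-2-en-1-yl)chroman-6-yl]-N-[(1S)-1-phenylethyl]hexanamide | CCC[C@H](CC(=O)N[C@@H](C)c1ccccc1)c1c(O)c2c(c(CC=C(C)C)c1OC)O[C@@H](C)[C@H](C)C2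
F7 | step 11 | (3S)-3-[(2S,3R)-5-hydroxy-7-methoxy-2,3-dimethyl-8-(3-methylbut-2-en-1-yl)chroman-6-yl]-N-[(1S)-1-phenylethyl]hexanamide | CCC[C@@H](CC(=O)N[C@@H](C)c1ccccc1)c1c(O)c2c(c(CC=C(C)C)c1OC)O[C@@H](C)[C@H](C)C2
F8 | step 1 | 5,7-dihydroxy-4-propyl-2H-chromen-2-one | CCCC1=CC(=O)Oc2cc(O)cc(O)c12
F9 | step 1 | 5-hydroxy-2-oxo-4-propyl-2H-chromen-7-yl trifluoromethanesulfonate | CCCC1=CC(=O)Oc2cc(OS(=O)(=O)C(F)(F)F)cc(O)c12
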